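At late times, once the free monomer is used, the initiator that outlived it keeps turning monomer in chains into isomer of the product, so I ask how much initiator outlives it.

    free monomer + initiator → living end + monomer in chains (k1 = 43.8 M⁻¹ min⁻¹, Ea1 = 41.0 kJ mol⁻¹)
    free monomer + living end → monomer in chains + living end, rate k2*[living end]*[free monomer] (k2 = 4940 M⁻¹ min⁻¹, Ea2 = 56.0 kJ mol⁻¹)
    monomer in chains + initiator ⇌ isomer of the product + initiator, rate k3*[initiator]*[monomer in chains] forward; the back reaction follows from the equilibrium constant (K3 = 2.2, k3 = 296 M⁻¹ min⁻¹, Ea3 = 61.0 kJ mol⁻¹, ΔH3 = −3.00 kJ mol⁻¹)
    (constants at 100 °C)

the same everywhere: free monomer 0.020 M; initiator 100 µM; time 25 min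

| flask | temperature |
|---|---|
| north-west | 80 °C |
| east | 120 °C |
| south-west | 140 °C |
| north | 100 °C |

- constants are those at 100 °C; use the activation energies and enthalpies for any other temperature

1. the flask with the highest share of monomer in chains in all that became monomer in chains or isomer of the product ("all alike" if they lie within 1.5 percentage points) (north-west / east / south-west / north / all alike)
2. share of monomer in chains in all that became monomer in chains or isomer of the product, north-west
3. share of monomer in chains in all that became monomer in chains or isomer of the product, east
4. share of monomer in chains in all that became monomer in chains or isomer of the product, south-west
5. share of monomer in chains in all that became monomer in chains or isomer of the product, north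

I write the balance of the initiator, the reagent charged in the smaller amount. Every initiator lost leaves a living end that competes for free monomer, and growth beats initiation by kP/kI = 113 at the reference temperature. Dividing the free monomer balance by the initiator balance and integrating to the end of the free monomer gives, for large kP/kI, a surviving fraction s = exp(−1 − a), where a is kI/kP times the charged ratio of free monomer to initiator. The surviving initiator then makes isomerisation a pseudo-first-order relaxation towards K, with kX its forward constant. K moves from 2.32 in north-west to 2.00 in south-west, so I hold it at 2.2.

Everything folds into Λ = (1 + 1/K)·kX·s·c(initiator)·t. For north-west it is 0.0126, the exposure, which is the run counted in relaxation times. It is 0.269 for east, 0.875 for south-west and 0.0672 for north.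

The share of monomer in chains is 1 − (1 − exp(−Λ))/(1 + 1/K). That reads 99.1% for north-west, 83.8% for east, 59.9% for south-west and 95.5% for north, and the highest stands in north-west. One number is not quite enough. In north-west the growth time 5.63 min is about a quarter of the run, and during it more initiator stands than s counts, so I expect my share there to read high.

The forecast names north-west, with 98.8% for north-west, 82.3% for east, 57% for south-west and 95% for north, on the ground that “the initiator is only partly used up”. For south-west it stands 2.9 percentage points below mine.

The simulation gives north-west, with 98.8% for north-west, 82.3% for east, 57.0% for south-west and 95.0% for north. In north-west the half-life of monomer in chains by forward isomerisation alone, at the initiator of 25.0 min, is 30 h, longer than the run of 25 min. Read back through my share with K held at 2.2, the 98.8% of north-west is an exposure of 0.0173 against my 0.0126, and the initiator there stands at 5.85% after 12.5 min and 3.95% after 25.0 min. A neighbour of north-west charged with 2.5 × 10⁻⁴ M of initiator has exposure 0.128, hence a share of 91.7%, and it reads 90.8%, lower than the north flask's 95.0%.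

The rate constants are made up; no experiment stands behind them.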